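**Retrosynthetic overview**
- The target is the endo (3'',4''-cis, 4'',5''-trans) Diels–Alder adduct of morachalcone A (dienophile) and dehydroprenyl-isobavachalcone (diene); the last step is global deacetylation of its hexaacetate.
- The only ring formed is the cyclohexene, made in one intermolecular, endo- and enantioselective Diels–Alder reaction catalysed by a chiral Brønsted acid; it sets all three stereocentres.
- Dienophile: morachalcone A 4',2,4-triacetate (2'-OH free), from a Claisen–Schmidt condensation of 3-prenylresacetophenone, then selective acetylation.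
- Diene: isobavachalcone triacetate, then Schenck ene reaction/reduction and dehydration of the prenyl group.
- Both chalcones come from one ketone, made by C-prenylation of 2,4-dihydroxyacetophenone; all four aromatic rings are bought.

Assumption: the SMILES is read as the (3''S,4''R,5''S) endo adduct, i.e. (1S,5S,6R) on the cyclohexene, and the two MOM-protected hydroxybenzaldehydes are taken as catalogue compounds.

**Route**

Step 1
Reactants: 1 2,4-dihydroxyacetophenone; 2 prenyl bromide (1-bromo-3-methylbut-2-ene)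
Product: 3 1-[2,4-dihydroxy-3-(3-methylbut-2-en-1-yl)phenyl]ethan-1-one
Conditions: KOH (10% aq., 2 equiv), 2 (1.0 equiv), 0 °C → rt, 4 h; chromatography
Reagents that add atoms: none
Why: Phenoxide C-alkylation (C-prenylation): the dianion of 1 is most nucleophilic at C3 between the two oxygens and attacks the allylic bromide; the yield is modest, and O-prenyl and 5-prenyl by-products are removed by chromatography.

Step 2
Reactants: 3 1-[2,4-dihydroxy-3-(3-methylbut-2-en-1-yl)phenyl]ethan-1-one; 4 2,4-bis(methoxymethoxy)benzaldehyde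
Product: 6 morachalcone A, (E)-1-[2,4-dihydroxy-3-(3-methylbut-2-en-1-yl)phenyl]-3-(2,4-dihydroxyphenyl)prop-2-en-1-one, via bis-MOM morachalcone A 5 (not isolated)
Conditions: KOH (60% aq.), EtOH, 40 °C, 36 h, Ar; then acidify and 3 M HCl in MeOH, rt → 40 °C, 3 h
Reagents that add atoms: none
Why: Claisen–Schmidt aldol condensation (E1cB dehydration gives the E-enone and tolerates the free ring A phenoxides), followed by acid-catalysed acetal exchange of the two MOM ethers in methanol under conditions mild enough to leave the prenyl group uncyclised.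

Step 3
Reactants: 6 morachalcone A
Product: 7 morachalcone A 4',2,4-triacetate, (E)-1-[4-acetoxy-2-hydroxy-3-(3-methylbut-2-en-1-yl)phenyl]-3-(2,4-diacetoxyphenyl)prop-2-en-1-one
Conditions: Ac2O (3.2 equiv), pyridine, 0 °C, 2 h
Reagents that add atoms: acetic anhydride, CC(=O)OC(C)=O
Why: Chemoselective O-acetylation: the 2'-OH is locked in a hydrogen bond to the ketone and is the least nucleophilic phenol, so only the other three are acylated at 0 °C.

Step 4
Reactants: 3 1-[2,4-dihydroxy-3-(3-methylbut-2-en-1-yl)phenyl]ethan-1-one; 8 4-(methoxymethoxy)benzaldehyde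
Product: 10 isobavachalcone, (E)-1-[2,4-dihydroxy-3-(3-methylbut-2-en-1-yl)phenyl]-3-(4-hydroxyphenyl)prop-2-en-1-one, via MOM-isobavachalcone 9 (not isolated)
Conditions: KOH (60% aq.), EtOH, 40 °C, 36 h, Ar; then acidify and 3 M HCl in MeOH, rt → 40 °C, 3 h
Reagents that add atoms: none
Why: Same Claisen–Schmidt condensation and one-pot MOM acetal exchange as in step 2, giving the E-chalcone.

Step 5
Reactants: 10 isobavachalcone
Product: 11 isobavachalcone triacetate, (E)-1-[2,4-diacetoxy-3-(3-methylbut-2-en-1-yl)phenyl]-3-(4-acetoxyphenyl)prop-2-en-1-one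
Conditions: Ac2O (5 equiv), Et3N, DMAP (10 mol%), CH2Cl2, rt, 6 h
Reagents that add atoms: acetic anhydride, CC(=O)OC(C)=O
Why: Exhaustive DMAP-catalysed acetylation also acylates the chelated 2'-OH, which protects the ortho-phenols from chromene formation and makes this enone less basic than that of 7 for the later acid-catalysed step.

Step 6
Reactants: 11 isobavachalcone triacetate
Product: 13 (E)-1-{2,4-diacetoxy-3-[(E)-3-hydroxy-3-methylbut-1-en-1-yl]phenyl}-3-(4-acetoxyphenyl)prop-2-en-1-one, via tertiary allylic hydroperoxide 12 (not isolated)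
Conditions: O2 (1 atm), methylene blue (2 mol%), CH2Cl2, 0 °C, red LED (660 nm); then PPh3 (1.2 equiv), 0 °C → rt
Reagents that add atoms: dioxygen (singlet oxygen made in the flask), O=O
Why: Schenck ene reaction: singlet oxygen abstracts a benzylic allylic hydrogen and shifts the double bond into conjugation to give the E tertiary hydroperoxide, which PPh3 reduces in the same flask; red light excites only the sensitiser, so the chalcone does not isomerise, and the minor secondary regioisomer is removed by chromatography.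

Step 7
Reactants: 13 tertiary allylic alcohol
Product: 14 (E)-1-{2,4-diacetoxy-3-[(E)-3-methylbuta-1,3-dien-1-yl]phenyl}-3-(4-acetoxyphenyl)prop-2-en-1-one
Conditions: Martin sulfurane Ph2S[OC(CF3)2Ph]2 (1.3 equiv), CH2Cl2, 0 °C, 30 min; use promptly
Reagents that add atoms: none
Why: Martin sulfurane dehydration of a tertiary allylic alcohol (loss of a methyl proton from the alkoxysulfonium/allyl cation) under neutral conditions that leave the acetates, the enone and the E styrenic double bond untouched.

Step 8
Reactants: 7 morachalcone A 4',2,4-triacetate; 14 dienyl chalcone triacetate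
Product: 15 hexaacetate of the target with the 2-OH of the prenylated benzoyl ring free, (1S,5S,6R) on the cyclohexene (1,6-cis, 5,6-trans)
Conditions: 7 (1.0 equiv), 14 (1.5 equiv), (S,S)-IDPi Brønsted acid (imidodiphosphorimidate from two (S)-3,3'-diphenyl-BINOL units with N-triflyl groups, 5 mol%), 5 Å MS, CH2Cl2, −40 °C, 72 h, dark
Reagents that add atoms: none
Why: Proposed new method: a strong, confined chiral imidodiphosphorimidate acid protonates the ketone of 7 (held s-cis and planar by its 2'-OH···O=C hydrogen bond, with the phenol offering a second contact to a sulfonyl oxygen of the anion), and in this contact ion pair the chiral anion covers the Cα-Re/Cβ-Re face, so diene 14 adds endo to the Si,Si face with its CH2 terminus bonding to Cβ, setting C1(S), C6(R) and C5(S) of the ring in one asymmetric Diels–Alder reaction, while the less basic 2'-acetoxy enone of 14 stays unactivated; the closest known reaction types are imidodiphosphorimidate-catalysed Diels–Alder reactions of simple unsaturated ketones and dienones with cyclopentadiene and the stoichiometric chiral-borate-promoted Diels–Alder reaction of 2'-hydroxychalcones.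

Step 9
Reactants: 15 hexaacetate adduct
Product: 16 CNP0283121.1, (E)-1-{2,4-dihydroxy-3-[(1S,5S,6R)-6-[2,4-dihydroxy-3-(3-methylbut-2-en-1-yl)benzoyl]-5-(2,4-dihydroxyphenyl)-3-methylcyclohex-2-en-1-yl]phenyl}-3-(4-hydroxyphenyl)prop-2-en-1-one
Conditions: K2CO3 (0.5 equiv), degassed MeOH, 0 °C → rt, 1 h, Ar; pH 6 phosphate buffer work-up (no strong acid)
Reagents that add atoms: none
Why: Base-catalysed transesterification (methanolysis) of six aryl acetates is much faster than enolisation at C6, because the freed ortho/para phenoxides turn both ketones into vinylogous carboxylates, so no stereocentre is touched; strong acid is avoided because it would ketalise the product.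

**Compound list**
1 | 2,4-dihydroxyacetophenone | CC(=O)c1ccc(O)cc1O | starting material
2 | prenyl bromide | CC(C)=CCBr | starting material
3 | 1-[2,4-dihydroxy-3-(3-methylbut-2-en-1-yl)phenyl]ethan-1-one | CC(=O)c1ccc(O)c(CC=C(C)C)c1O | intermediate
4 | 2,4-bis(methoxymethoxy)benzaldehyde | O=Cc1ccc(OCOC)cc1OCOC | starting material
5 | bis-MOM morachalcone A, (E)-3-[2,4-bis(methoxymethoxy)phenyl]-1-[2,4-dihydroxy-3-(3-methylbut-2-en-1-yl)phenyl]prop-2-en-1-one | O=C(/C=C/c1ccc(OCOC)cc1OCOC)c1ccc(O)c(CC=C(C)C)c1O | intermediate (not isolated)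
6 | morachalcone A | O=C(/C=C/c1ccc(O)cc1O)c1ccc(O)c(CC=C(C)C)c1O | intermediate
7 | morachalcone A 4',2,4-triacetate (2'-OH free) | CC(=O)Oc1ccc(/C=C/C(=O)c2ccc(OC(C)=O)c(CC=C(C)C)c2O)c(OC(C)=O)c1 | intermediate
8 | 4-(methoxymethoxy)benzaldehyde | O=Cc1ccc(OCOC)cc1 | starting material
9 | MOM-isobavachalcone, (E)-1-[2,4-dihydroxy-3-(3-methylbut-2-en-1-yl)phenyl]-3-[4-(methoxymethoxy)phenyl]prop-2-en-1-one | O=C(/C=C/c1ccc(OCOC)cc1)c1ccc(O)c(CC=C(C)C)c1O | intermediate (not isolated)
10 | isobavachalcone | O=C(/C=C/c1ccc(O)cc1)c1ccc(O)c(CC=C(C)C)c1O | intermediate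
11 | isobavachalcone triacetate | CC(=O)Oc1ccc(/C=C/C(=O)c2ccc(OC(C)=O)c(CC=C(C)C)c2OC(C)=O)cc1 | intermediate
12 | tertiary allylic hydroperoxide, (E)-1-{2,4-diacetoxy-3-[(E)-3-hydroperoxy-3-methylbut-1-en-1-yl]phenyl}-3-(4-acetoxyphenyl)prop-2-en-1-one | CC(=O)Oc1ccc(/C=C/C(=O)c2ccc(OC(C)=O)c(/C=C/C(C)(C)OO)c2OC(C)=O)cc1 | intermediate (not isolated)
13 | tertiary allylic alcohol, (E)-1-{2,4-diacetoxy-3-[(E)-3-hydroxy-3-methylbut-1-en-1-yl]phenyl}-3-(4-acetoxyphenyl)prop-2-en-1-one | CC(=O)Oc1ccc(/C=C/C(=O)c2ccc(OC(C)=O)c(/C=C/C(C)(C)O)c2OC(C)=O)cc1 | intermediate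
14 | dienyl chalcone triacetate, (E)-1-{2,4-diacetoxy-3-[(E)-3-methylbuta-1,3-dien-1-yl]phenyl}-3-(4-acetoxyphenyl)prop-2-en-1-one | CC(=O)Oc1ccc(/C=C/C(=O)c2ccc(OC(C)=O)c(/C=C/C(C)=C)c2OC(C)=O)cc1 | intermediate
15 | hexaacetate adduct, (1S,5S,6R), 2-OH of the prenylated benzoyl ring free | CC(C)=CCc1c(OC(C)=O)ccc(C(=O)[C@H]2[C@@H](c3c(OC(C)=O)ccc(C(=O)/C=C/c4ccc(OC(C)=O)cc4)c3OC(C)=O)C=C(C)C[C@@H]2c2ccc(OC(C)=O)cc2OC(C)=O)c1O | intermediate
16 | CNP0283121.1 | CC(C)=CCc1c(O)ccc(C(=O)[C@H]2[C@@H](c3c(O)ccc(C(=O)/C=C/c4ccc(O)cc4)c3O)C=C(C)C[C@@H]2c2ccc(O)cc2O)c1O | target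

**Step count and risks**
Total: 9 steps (steps 2, 4 and 6 each run two operations in one flask). Longest linear sequence: 7 steps (steps 1, 4, 5, 6, 7, 8, 9).

Most likely to fail, step 8 (the proposed new Diels–Alder reaction). The large ion pair may turn over slowly, the acid may close the prenyl group of 7 onto its 2'-OH or oligomerise 14, exo adduct or self-adduct of 14 may form, and the facial sense of the (S,S) catalyst is a model prediction that must be checked on the first run (the (R,R) catalyst is equally accessible). The fallback is known chemistry with a different activation mode: 7 is bound through its free 2'-OH as a tetracoordinate chelate to a stoichiometric chiral borate preformed from BH3·THF, AcOH and the appropriate enantiomer of VANOL (2.5 equiv each, THF, 4 Å MS, rt; sense of induction to be established on the first run), and diene 14 is then added. This sets out from 7 and 14 and comes back at 15, with the exo isomer separated by chromatography; it makes no new compound.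

Second, step 6 (ene regioselectivity and the sensitivity of 13 and 14). The fallback builds the diene by cross-coupling. It sets out from 1: iodination (I2, HIO3, aq. EtOH, rt) gives 1-(2,4-dihydroxy-3-iodophenyl)ethan-1-one F1. Claisen–Schmidt condensation with 8 (KOH, EtOH) gives (E)-1-(2,4-dihydroxy-3-iodophenyl)-3-[4-(methoxymethoxy)phenyl]prop-2-en-1-one F2, which is cleaved in the same flask (HCl, MeOH) to (E)-1-(2,4-dihydroxy-3-iodophenyl)-3-(4-hydroxyphenyl)prop-2-en-1-one F3. Acetylation (Ac2O, Et3N, DMAP) gives (E)-1-(2,4-diacetoxy-3-iodophenyl)-3-(4-acetoxyphenyl)prop-2-en-1-one F4. Suzuki–Miyaura coupling of F4 with the (E)-3-methylbuta-1,3-dien-1-yl pinacol boronate (C=C(C)/C=C/B1OC(C)(C)C(C)(C)O1; Pd(dppf)Cl2, anhydrous CsF, dioxane, 60 °C) comes back at 14.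

Third, step 1 (modest regioselectivity of direct C-prenylation). The fallback is a Claisen route, setting out from 1: selective 4-O-alkylation with 3-chloro-3-methylbut-1-yne (K2CO3, KI, CuI cat., acetone, reflux) gives 1-{2-hydroxy-4-[(2-methylbut-3-yn-2-yl)oxy]phenyl}ethan-1-one F5. Semi-hydrogenation (H2, Pd/CaCO3 poisoned with Pb(OAc)2, quinoline, EtOAc) gives 1-{2-hydroxy-4-[(2-methylbut-3-en-2-yl)oxy]phenyl}ethan-1-one F6. Aromatic Claisen rearrangement (N,N-diethylaniline, 130 °C) moves the allyl unit to C3 with inversion to the prenyl group and comes back at 3.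

**Further compounds**
F0 | step 8 | none | none
F1 | step 6 | 1-(2,4-dihydroxy-3-iodophenyl)ethan-1-one | CC(=O)c1ccc(O)c(I)c1O
F2 | step 6 | (E)-1-(2,4-dihydroxy-3-iodophenyl)-3-[4-(methoxymethoxy)phenyl]prop-2-en-1-one | O=C(/C=C/c1ccc(OCOC)cc1)c1ccc(O)c(I)c1O
F3 | step 6 | (E)-1-(2,4-dihydroxy-3-iodophenyl)-3-(4-hydroxyphenyl)prop-2-en-1-one | O=C(/C=C/c1ccc(O)cc1)c1ccc(O)c(I)c1O
F4 | step 6 | (E)-1-(2,4-diacetoxy-3-iodophenyl)-3-(4-acetoxyphenyl)prop-2-en-1-one | CC(=O)Oc1ccc(/C=C/C(=O)c2ccc(OC(C)=O)c(I)c2OC(C)=O)cc1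
F5 | step 1 | 1-{2-hydroxy-4-[(2-methylbut-3-yn-2-yl)oxy]phenyl}ethan-1-one | CC(=O)c1ccc(OC(C)(C)C#C)cc1O
F6 | step 1 | 1-{2-hydroxy-4-[(2-methylbut-3-en-2-yl)oxy]phenyl}ethan-1-one | CC(=O)c1ccc(OC(C)(C)C=C)cc1O
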